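All runs are calculated from invented constants, noise included.

all flasks: free monomer 21 mM; initiator 5 mol%

| run | transfer agent | remark | time |
|---|---|---|---|
| eta | 0.65 mM | run made earlier |  |
| theta | 0.84 mM | run made earlier |  |
| delta | 1.4 mM | run made earlier |  |
| summer | 0.630 mM |  | 6.0 min |
| noon | 1.30 mM |  | 6.0 min |

| run | time / min | monomer in chains / % | over-reaction product / % | free monomer / % |
|---|---|---|---|---|
| eta | 0.500 | 14.1 | 0 | 84.9 |
| eta | 1.50 | 37.4 | 0.8 | 61.1 |
| eta | 3.00 | 61.5 | 0.5 | 37.5 |
| eta | 4.00 | 71.4 | 2.0 | 26.1 |
| eta | 6.00 | 85.6 | 2.1 | 13.4 |
| theta | 1.33 | 23.7 | 0 | 74.9 |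
| theta | 2.50 | 33.2 | 0.8 | 65.0 |
| theta | 4.00 | 44.9 | 0.3 | 53.1 |
| theta | 5.00 | 54.3 | 2.1 | 47.6 |
| theta | 6.00 | 58.6 | 0.9 | 42.0 |
| delta | 0.500 | 8.7 | 0.8 | 90.5 |
| delta | 1.50 | 12.1 | 0 | 88.6 |
| delta | 3.00 | 12.8 | 0 | 87.1 |
| delta | 4.00 | 11.8 | 0.5 | 87.1 |
| delta | 6.00 | 11.6 | 0.6 | 86.4 |

(standard deviation of a reading: 1 percentage point)

1. which of these there is most of at the end, counted by the free monomer in it, summer (monomer in chains / free monomer / over-reaction product)
2. which of these there is most of at the end, counted by the free monomer in it, noon (monomer in chains / free monomer / over-reaction product)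
3. how much there is at the end of the one of these that leads, in percent of the free monomer charged: summer
4. how much there is at the end of the one of these that leads, in percent of the free monomer charged: noon

Eta, theta and delta differ in [transfer agent], so the logarithm of free monomer against time is the reading to take. From first to last reading, eta falls at a pseudo-first-order constant of 0.336 min⁻¹ and theta at 0.124 min⁻¹, while delta stands at 87.1% after 3.00 min and 86.4% after 6.00 min. My reckoning takes two amounts: [transfer agent], and the concentration of living ends that the initiator supplies. If each transfer agent kills one end and the constant follows the surviving ends, eta and theta give 0.951 mM, the end budget, a reading that carries their scatter.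

The ratio of [transfer agent] to budget is 0.662 in summer: [transfer agent] is less than the budget, so ends should survive there, with a constant of 0.358 min⁻¹. Carried on from eta's last reading, that reckons 11.7% free monomer and, after eta's 2.1% of over-reaction product, 86.2% in chains. In noon the ratio is 1.37: [transfer agent] is more than the budget, so noon should stall like delta, with 0.349 mM of transfer agent over.

The forecast gives monomer in chains at 85.5% (82% to 89%) for summer, slightly below my figure, and free monomer at 85.5% (80% to 89%) for noon, holding that “the transfer agent quickly shuts down most of the active catalyst”.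

The flask gives monomer in chains at 86.7% in summer and free monomer at 86.0% in noon.

    free monomer + living end → monomer in chains + living end, rate k1*[living end]*[free monomer] (k = 19.0 L mol⁻¹ s⁻¹)
    living end + transfer agent → dead chain (kL = 240 L mol⁻¹ s⁻¹)
    2 initiator → spent initiator (k = 6.00 L mol⁻¹ s⁻¹)
    free monomer + initiator → living end + monomer in chains (k = 2.70 L mol⁻¹ s⁻¹)
    initiator + monomer in chains → initiator + over-reaction product (k = 5.70 L mol⁻¹ s⁻¹)

After 6.00 min, noon keeps 27% of its transfer agent, 0.355 mM against the 0.349 mM reckoned from the budget. At 0.391 min, noon's initiator has a half-life of 0.22 min by its step with free monomer, far shorter than the 17 min of free monomer by that step.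

A neighbour of noon has 13 mM free monomer at the same loading of initiator and the same [transfer agent], so the budget, taken as following the initiator charge, scales to 0.589 mM, a ratio of 2.21, and that neighbour should stall with 0.711 mM of transfer agent over. Computed, it holds 0.585 mM of dead chain, with 55% of the transfer agent and 91.0% of the free monomer left.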